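Ring A carries the adjacent centres C4 (quaternary, CH3/CO2H) and C5 (H), and C10 is the branch point joined to C1, C5 and C9. Cutting C3–C4 and C5–C10 therefore turns ring A into a C10=C1(OSi)–C2=C3 diene and a C4=C5 (E)-2-methylenal that are already linked by the C6–C9 chain of ring B. One catalyst-controlled intramolecular Diels–Alder reaction of this acyclic silyloxytrienal, whose C8 centre comes from (R)-citronellal, closes both rings and sets C4 and C5. The adduct's C1 enol ether and C9 methylene then become the Δ9(10)-enone that takes up the side chain at C9 and leaves the Δ1(10) alkene.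

Key step: step 10

Conventions, assumption and design remarks
- Terpenoid (halimane) numbering is used for atoms: ring A = C1–C5, C10; ring B = C5–C10; C17 = CH3 on C8; C18 = carboxyl carbon and C19 = CH3 on C4; C20 = CH3 on C9; C11–C16 = side chain. The target is (4S,5S,8R,9S,13E).
- Assumption: the sense of induction in step 10 is taken from the usual model for 2-substituted enals on the protonated oxazaborolidine (formyl C–H against the ring oxygen, s-trans enal), which points to the (R)-prolinol-derived catalyst; if the sense proves opposite, the (S)-catalyst is used with no other change.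
- Chain length: diene and dienophile must be joined by four atoms (C6–C9), so a five-carbon C5–C9 chain carrying the C8 methyl is required. An α-methyl-γ-butyrolactone-type C4 unit is one carbon short and would close a five-membered ring. (R)-Citronellal supplies C5–C10 and C17 intact.
- C8 is brought in enantiopure and not equilibrated later, because the two C8 epimers of the Δ9(10)-enone are expected to be close in energy. The catalyst then only has to decide a diastereomer ratio, and the enantiomeric purity of the target is that of 1.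
- The diene is made from a β,γ-unsaturated vinyl ketone whose only enolisable position is C10, so C8–H is never acidified on the way to the precursor.

Step 1
Reactants: 1 (R)-citronellal; 2 methyl methacrylate
Product: 3 methyl (2E,6R)-2,6-dimethyl-8-oxooct-2-enoate
Conditions: second-generation Hoveyda–Grubbs catalyst (C31H38Cl2N2ORu, 3 mol%), neat 2 (10 equiv), 2,6-di-tert-butyl-4-methylphenol (cat.), 85 °C, N2 purge
Reagents that add atoms: methyl methacrylate (2), C=C(C)C(=O)OC
Why: Olefin cross-metathesis exchanges the isopropylidene end of the prenyl group (lost as volatile isobutene) for the methacrylate unit, the trisubstituted enoate forming as the thermodynamically preferred E isomer, while the aldehyde and the C8 centre are not involved.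

Step 2
Reactants: 3 methyl (2E,6R)-2,6-dimethyl-8-oxooct-2-enoate; 4 formaldehyde
Product: 5 methyl (2E,6R)-7-formyl-2,6-dimethylocta-2,7-dienoate
Conditions: 37% aq. HCHO, pyrrolidine (10 mol%), propanoic acid (10 mol%), i-PrOH, 45 °C
Reagents that add atoms: formaldehyde (4), C=O
Why: Amine-catalysed α-methylenation (Mannich condensation of the enamine of 3 with formaldehyde, then elimination) installs C20 on C9, and C8, being β to the aldehyde, cannot epimerise.

Step 3
Reactants: 5 methyl (2E,6R)-7-formyl-2,6-dimethylocta-2,7-dienoate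
Product: 6 methyl (2E,6R)-7-(hydroxymethyl)-2,6-dimethylocta-2,7-dienoate
Conditions: NaBH4, CeCl3·7H2O, MeOH, −20 °C
Reagents that add atoms: none
Why: Luche reduction gives clean 1,2-reduction of the 2-substituted acrolein without conjugate reduction and leaves the enoate untouched.

Step 4
Reactants: 6 methyl (2E,6R)-7-(hydroxymethyl)-2,6-dimethylocta-2,7-dienoate
Product: 7 methyl (2E,6R)-7-(bromomethyl)-2,6-dimethylocta-2,7-dienoate
Conditions: CBr4, PPh3, CH2Cl2, 0 °C
Reagents that add atoms: tetrabromomethane, BrC(Br)(Br)Br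
Why: The Appel reaction converts the primary allylic alcohol into the bromide under neutral conditions, and allylic transposition is of no consequence because both termini of the 2-substituted allyl unit are CH2.

Step 5
Reactants: 7 methyl (2E,6R)-7-(bromomethyl)-2,6-dimethylocta-2,7-dienoate; 8 acrolein
Product: 10 methyl (2E,6R)-9-hydroxy-2,6-dimethyl-7-methylideneundeca-2,10-dienoate (both carbinol epimers), via allylzinc bromide 9 (not isolated)
Conditions: Zn dust, THF/sat. aq. NH4Cl, 0 °C → rt
Reagents that add atoms: acrolein (8), C=CC=O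
Why: The zinc-mediated Barbier allylation adds the allyl unit 1,2 to acrolein and forms the C10–C1 bond, the enoate being inert to the allylzinc species and the new carbinol centre being removed in step 6.

Step 6
Reactants: 10 methyl (2E,6R)-9-hydroxy-2,6-dimethyl-7-methylideneundeca-2,10-dienoate
Product: 11 methyl (2E,6R)-2,6-dimethyl-7-methylidene-9-oxoundeca-2,10-dienoate
Conditions: Dess–Martin periodinane, NaHCO3, CH2Cl2, 0 °C; used at once
Reagents that add atoms: none
Why: Buffered Dess–Martin oxidation gives the β,γ-unsaturated vinyl ketone without base or acid that would move the C9 methylene into conjugation.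

Step 7
Reactants: 11 methyl (2E,6R)-2,6-dimethyl-7-methylidene-9-oxoundeca-2,10-dienoate
Product: 12 methyl (2E,6R,8Z)-9-(tert-butyldimethylsilyloxy)-2,6-dimethyl-7-methylideneundeca-2,8,10-trienoate
Conditions: TBSOTf, Et3N, CH2Cl2, −78 °C
Reagents that add atoms: tert-butyldimethylsilyl trifluoromethanesulfonate, CC(C)(C)[Si](C)(C)OS(=O)(=O)C(F)(F)F
Why: Soft enolisation can only occur at C10, which is activated by both the carbonyl and the C9 methylene, and the (8Z) enol ether (C9 cis to oxygen, trans to the vinyl group) is expected because it avoids A(1,3) strain between the branched C9 and the vinyl group.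

Step 8
Reactants: 12 methyl (2E,6R,8Z)-9-(tert-butyldimethylsilyloxy)-2,6-dimethyl-7-methylideneundeca-2,8,10-trienoate
Product: 13 (2E,6R,8Z)-9-(tert-butyldimethylsilyloxy)-2,6-dimethyl-7-methylideneundeca-2,8,10-trien-1-ol
Conditions: i-Bu2AlH (2.2 equiv), CH2Cl2, −78 °C; aq. potassium sodium tartrate
Reagents that add atoms: none
Why: Low-temperature aluminium hydride reduction takes the conjugated ester to the allylic alcohol, and the silyl dienol ether is stable to the hydride and to the neutral tartrate work-up.

Step 9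
Reactants: 13 (2E,6R,8Z)-9-(tert-butyldimethylsilyloxy)-2,6-dimethyl-7-methylideneundeca-2,8,10-trien-1-ol
Product: 14 (2E,6R,8Z)-9-(tert-butyldimethylsilyloxy)-2,6-dimethyl-7-methylideneundeca-2,8,10-trienal
Conditions: activated MnO2 (excess), CH2Cl2, rt; filtered and used cold without delay
Reagents that add atoms: none
Why: Allylic oxidation with MnO2 is neutral and selective for the allylic alcohol, giving the (E)-enal without acid or base that would cleave the enol ether.

Step 10
Reactants: 14 (2E,6R,8Z)-9-(tert-butyldimethylsilyloxy)-2,6-dimethyl-7-methylideneundeca-2,8,10-trienal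
Product: 15 (4S,5S,8R,10R)-cycloadduct: trans-fused decalin with the C1 tert-butyldimethylsilyl enol ether (C1=C2); exocyclic C9=CH2; CH3 and CHO on C4; CH3 on C8
Conditions: (R)-B-(2-methylphenyl)oxazaborolidine C24H24BNO from (R)-α,α-diphenylprolinol (20 mol%), (CF3SO2)2NH (18 mol%), CH2Cl2, −78 → −40 °C
Reagents that add atoms: none
Why: The protonated oxazaborolidine binds the formyl oxygen of 14 (formyl C–H against the ring oxygen, s-trans enal) and lowers the enal LUMO, so the silyl dienol ether adds in a concerted but asynchronous [4+2] in which its nucleophilic terminus C10 (enol-ether β-carbon) bonds to the enal β-carbon C5 ahead of C3–C4. The closest known reaction type is the cationic-oxazaborolidine-catalysed enantioselective Diels–Alder reaction of 2-substituted enals with 2-silyloxydienes, including its intramolecular trienal form. Ring B closes by the tethered (type 1) mode, the C5–C10 bond completing a six-membered ring over the four tether atoms C6–C9, and ring A is the cyclohexene formed by the cycloaddition itself (C5–C10 plus C3–C4). C4 and C5 arise together: their relative configuration (formyl cis to H5) follows from suprafacial addition to the (E)-enal and their absolute configuration from the catalyst, which shields one enal face so that the diene adds to the face that is Si at C4 and Re at C5; C10 depends only on the endo/exo mode (the endo-formyl, trans-fused adduct is drawn) and is planarised in step 11, and C8 comes unchanged from 1. The selectivity that has to be won is this enal-face choice against the tether, whose C8 methyl prefers an equatorial site that favours the other face in the endo mode; because C8 is enantiopure, any leakage gives a separable diastereomer and not the enantiomer. Chemo- and regioselectivity are secured by the substrate, since only the C10=C1–C2=C3 diene can reach the enal through a six-membered tether (the cross-conjugated C9 methylene could only give a bridgehead alkene) and the (8Z) enol ether keeps the tether on the outer position of the diene.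

Step 11
Reactants: 15 (4S,5S,8R,10R)-cycloadduct
Product: 17 (4S,5R,8R)-enone aldehyde: Δ9(10)-octalin-1-one with CH3 on C9 and C8 and with CH3 and CHO on C4, via β,γ-unsaturated ketone 16 (not isolated)
Conditions: Bu4NF (1.1 equiv), THF, 0 °C; then DBU (0.3 equiv), rt; aq. NH4Cl
Reagents that add atoms: none
Why: Fluoride cleaves the silyl enol ether to the C1 ketone, and the amidine base moves the C9 methylene into conjugation through the C10 enolate (protonation at C20), which erases C10, while C8 is kept because γ-deprotonation of the product is far slower than α-deprotonation at the doubly activated C10 (the C5 descriptor changes by priority only).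

Step 12
Reactants: 17 (4S,5R,8R)-enone aldehyde
Product: 18 (4S,5S,8R)-enone acid: 4,8,9-trimethyl-1-oxo-Δ9(10)-octalin-4-carboxylic acid (C18 acid)
Conditions: NaClO2, NaH2PO4, 2-methylbut-2-ene, t-BuOH/H2O, rt
Reagents that add atoms: sodium chlorite, [Na+].[O-]Cl=O
Why: Pinnick oxidation converts the non-enolisable neopentyl aldehyde into the acid, the tetrasubstituted enone being inert to chlorite and the alkene scavenger removing hypochlorous acid.

Step 13
Reactants: 18 (4S,5S,8R)-enone acid; 19 2-(trimethylsilyl)ethanol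
Product: 20 (4S,5S,8R)-enone 2-(trimethylsilyl)ethyl ester
Conditions: PPh3, diisopropyl azodicarboxylate, THF, 0 °C → rt
Reagents that add atoms: 2-(trimethylsilyl)ethanol (19), C[Si](C)(C)CCO
Why: In the Mitsunobu esterification the hindered carboxylate is the nucleophile at the activated primary carbon, so hindrance at the acyl carbon does not matter, and the resulting ester resists the Grignard reagent of step 18 yet falls to fluoride.

Step 14
Reactants: 21 tert-butyl(but-3-yn-1-yloxy)dimethylsilane; 4 formaldehyde (as paraformaldehyde)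
Product: 24 (2E)-5-(tert-butyldimethylsilyloxy)-3-methylpent-2-en-1-ol, via alkenyldimethylalane 22 (not isolated), via lithium alkenylaluminate 23 (not isolated)
Conditions: AlMe3 (2 equiv), Cp2ZrCl2 (20 mol%), CH2Cl2, 0 °C → rt; n-BuLi, THF, −78 °C; (CH2O)n, −78 °C → rt
Reagents that add atoms: trimethylaluminium, C[Al](C)C; formaldehyde (4), C=O
Why: Zirconium-catalysed syn-methylalumination of the terminal alkyne places CH3 on C13 and aluminium on C14, and the aluminate reacts with formaldehyde with retention, which fixes the (E)-trisubstituted alkene (C12 trans to C15).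

Step 15
Reactants: 24 (2E)-5-(tert-butyldimethylsilyloxy)-3-methylpent-2-en-1-ol
Product: 25 (2E)-5-(tert-butyldimethylsilyloxy)-1-(tert-butyldiphenylsilyloxy)-3-methylpent-2-ene
Conditions: TBDPSCl, imidazole, CH2Cl2, 0 °C → rt
Reagents that add atoms: tert-butyl(chloro)diphenylsilane, CC(C)(C)[Si](Cl)(c1ccccc1)c1ccccc1
Why: Standard silylation protects the C15 alcohol with a group that survives the acid of step 16 and the Grignard and palladium steps, and that is removed together with the TMSE ester in step 20.

Step 16
Reactants: 25 (2E)-5-(tert-butyldimethylsilyloxy)-1-(tert-butyldiphenylsilyloxy)-3-methylpent-2-ene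
Product: 26 (3E)-5-(tert-butyldiphenylsilyloxy)-3-methylpent-3-en-1-ol
Conditions: pyridinium p-toluenesulfonate (0.1 equiv), EtOH, rt
Reagents that add atoms: none
Why: Mild acid-catalysed ethanolysis removes the primary alkyl TBS ether much faster than the bulkier TBDPS ether.

Step 17
Reactants: 26 (3E)-5-(tert-butyldiphenylsilyloxy)-3-methylpent-3-en-1-ol
Product: 27 [(2E)-5-bromo-3-methylpent-2-en-1-yl]oxy(tert-butyl)diphenylsilane
Conditions: CBr4, PPh3, CH2Cl2, 0 °C
Reagents that add atoms: tetrabromomethane, BrC(Br)(Br)Br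
Why: Appel bromination of the primary homoallylic alcohol proceeds under neutral conditions that leave the allylic silyl ether and the alkene geometry untouched.

Step 18
Reactants: 27 [(2E)-5-bromo-3-methylpent-2-en-1-yl]oxy(tert-butyl)diphenylsilane; 20 (4S,5S,8R)-enone 2-(trimethylsilyl)ethyl ester
Product: 30 (4S,5S,8R,9S)-C1 enol triflate (C1=C10) carrying the silyl-protected side chain on C9, via Grignard reagent 28 (not isolated), via magnesium enolate 29 (not isolated)
Conditions: Mg, THF, rt; CuBr·SMe2 (20 mol%), 20, THF, −40 → −10 °C; then N-(5-chloropyridin-2-yl)bis(trifluoromethanesulfonyl)imide, −78 °C → rt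
Reagents that add atoms: N-(5-chloropyridin-2-yl)-1,1,1-trifluoro-N-(trifluoromethylsulfonyl)methanesulfonamide, O=S(=O)(N(c1ccc(Cl)cn1)S(=O)(=O)C(F)(F)F)C(F)(F)F
Why: Copper-catalysed conjugate addition of a Grignard reagent to a 2-alkylidenecyclohexanone (s-cis, pulegone-type enone) creates the quaternary C9 by axial attack on the face anti to the pseudoaxial C8 methyl (syn to H5 and H8), so that C20 ends cis to C17, and the regiodefined C1–C10 enolate is O-triflated in the same flask.

Step 19
Reactants: 30 (4S,5S,8R,9S)-C1 enol triflate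
Product: 31 (4S,5S,8R,9S,13E)-15-(tert-butyldiphenylsilyloxy)halima-1(10),13-dien-18-oic acid 2-(trimethylsilyl)ethyl ester
Conditions: Pd(OAc)2 (5 mol%), PPh3 (10 mol%), n-Bu3N, HCO2H, DMF, 60 °C
Reagents that add atoms: none
Why: Palladium-catalysed formate reduction of the enol triflate (oxidative addition, formate-to-hydride exchange with loss of CO2, reductive elimination) replaces OTf by H and leaves the double bond fixed at C1=C10.

Step 20
Reactants: 31 silyl ether TMSE ester
Product: 32 (4S,5S,8R,9S,13E)-15-hydroxyhalima-1(10),13-dien-18-oic acid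
Conditions: Bu4NF (4 equiv), THF, rt → 40 °C; aq. NH4Cl, then dilute citric acid
Reagents that add atoms: none
Why: Fluoride removes the TBDPS ether and fragments the TMSE ester by attack at silicon with loss of ethene, a cleavage that does not depend on access to the hindered acyl carbon.

Step 21
Reactants: 32 (4S,5S,8R,9S,13E)-15-hydroxyhalima-1(10),13-dien-18-oic acid; 33 propanoic anhydride
Product: 34 CNP0223570.1, (4S,5S,8R,9S,13E)-15-(propanoyloxy)halima-1(10),13-dien-18-oic acid
Conditions: (EtCO)2O (1.3 equiv), pyridine, DMAP (cat.), CH2Cl2, 0 °C → rt; then H2O/pyridine, dilute HCl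
Reagents that add atoms: propanoic anhydride (33), CCC(=O)OC(=O)CC
Why: DMAP-catalysed acylation esterifies the primary allylic alcohol, and any mixed anhydride at the hindered C18 carboxyl is hydrolysed at its unhindered propanoyl carbonyl during the aqueous pyridine work-up, which returns the free acid.

Compound list
1 | (R)-citronellal, (3R)-3,7-dimethyloct-6-enal | CC(C)=CCC[C@@H](C)CC=O | starting material
2 | methyl methacrylate | C=C(C)C(=O)OC | starting material
3 | methyl (2E,6R)-2,6-dimethyl-8-oxooct-2-enoate | COC(=O)/C(C)=C/CC[C@@H](C)CC=O | intermediate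
4 | formaldehyde (aqueous solution or paraformaldehyde) | C=O | starting material
5 | methyl (2E,6R)-7-formyl-2,6-dimethylocta-2,7-dienoate | COC(=O)/C(C)=C/CC[C@@H](C)C(=C)C=O | intermediate
6 | methyl (2E,6R)-7-(hydroxymethyl)-2,6-dimethylocta-2,7-dienoate | COC(=O)/C(C)=C/CC[C@@H](C)C(=C)CO | intermediate
7 | methyl (2E,6R)-7-(bromomethyl)-2,6-dimethylocta-2,7-dienoate | COC(=O)/C(C)=C/CC[C@@H](C)C(=C)CBr | intermediate
8 | acrolein | C=CC=O | starting material
9 | allylzinc bromide derived from 7 | COC(=O)/C(C)=C/CC[C@@H](C)C(=C)C[Zn]Br | intermediate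
10 | methyl (2E,6R)-9-hydroxy-2,6-dimethyl-7-methylideneundeca-2,10-dienoate (both carbinol epimers) | COC(=O)/C(C)=C/CC[C@@H](C)C(=C)CC(O)C=C | intermediate
11 | methyl (2E,6R)-2,6-dimethyl-7-methylidene-9-oxoundeca-2,10-dienoate | COC(=O)/C(C)=C/CC[C@@H](C)C(=C)CC(=O)C=C | intermediate
12 | methyl (2E,6R,8Z)-9-(tert-butyldimethylsilyloxy)-2,6-dimethyl-7-methylideneundeca-2,8,10-trienoate | COC(=O)/C(C)=C/CC[C@@H](C)C(=C)/C=C(\O[Si](C)(C)C(C)(C)C)C=C | intermediate
13 | (2E,6R,8Z)-9-(tert-butyldimethylsilyloxy)-2,6-dimethyl-7-methylideneundeca-2,8,10-trien-1-ol | OC/C(C)=C/CC[C@@H](C)C(=C)/C=C(\O[Si](C)(C)C(C)(C)C)C=C | intermediate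
14 | (2E,6R,8Z)-9-(tert-butyldimethylsilyloxy)-2,6-dimethyl-7-methylideneundeca-2,8,10-trienal (key-step precursor) | O=C/C(C)=C/CC[C@@H](C)C(=C)/C=C(\O[Si](C)(C)C(C)(C)C)C=C | intermediate
15 | (4S,5S,8R,10R)-cycloadduct: trans-fused decalin, C1 TBS enol ether (C1=C2), exocyclic C9=CH2, CH3 and CHO on C4, CH3 on C8 (key-step product) | C=C1[C@@H]2C(O[Si](C)(C)C(C)(C)C)=CC[C@](C)(C=O)[C@H]2CC[C@H]1C | intermediate
16 | (4S,5S,8R,10R)-β,γ-unsaturated keto aldehyde: C1 ketone, exocyclic C9=CH2, CH3 and CHO on C4 | C=C1[C@@H]2C(=O)CC[C@](C)(C=O)[C@H]2CC[C@H]1C | intermediate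
17 | (4S,5R,8R)-enone aldehyde: C1 ketone conjugated with C10=C9, CH3 on C9 and C8, CH3 and CHO on C4 | CC1=C2C(=O)CC[C@](C)(C=O)[C@H]2CC[C@H]1C | intermediate
18 | (4S,5S,8R)-enone acid (C18 carboxylic acid) | CC1=C2C(=O)CC[C@](C)(C(=O)O)[C@H]2CC[C@H]1C | intermediate
19 | 2-(trimethylsilyl)ethanol | C[Si](C)(C)CCO | starting material
20 | (4S,5S,8R)-enone 2-(trimethylsilyl)ethyl ester | CC1=C2C(=O)CC[C@](C)(C(=O)OCC[Si](C)(C)C)[C@H]2CC[C@H]1C | intermediate
21 | tert-butyl(but-3-yn-1-yloxy)dimethylsilane | C#CCCO[Si](C)(C)C(C)(C)C | starting material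
22 | [(1E)-4-(tert-butyldimethylsilyloxy)-2-methylbut-1-en-1-yl]dimethylalane | C[Al](C)/C=C(\C)CCO[Si](C)(C)C(C)(C)C | intermediate
23 | lithium butyl[(1E)-4-(tert-butyldimethylsilyloxy)-2-methylbut-1-en-1-yl]dimethylaluminate | [Li+].CCCC[Al-](C)(C)/C=C(\C)CCO[Si](C)(C)C(C)(C)C | intermediate
24 | (2E)-5-(tert-butyldimethylsilyloxy)-3-methylpent-2-en-1-ol | OC/C=C(\C)CCO[Si](C)(C)C(C)(C)C | intermediate
25 | (2E)-5-(tert-butyldimethylsilyloxy)-1-(tert-butyldiphenylsilyloxy)-3-methylpent-2-ene | CC(C)(C)[Si](OC/C=C(\C)CCO[Si](C)(C)C(C)(C)C)(c1ccccc1)c1ccccc1 | intermediate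
26 | (3E)-5-(tert-butyldiphenylsilyloxy)-3-methylpent-3-en-1-ol | CC(C)(C)[Si](OC/C=C(\C)CCO)(c1ccccc1)c1ccccc1 | intermediate
27 | [(2E)-5-bromo-3-methylpent-2-en-1-yl]oxy(tert-butyl)diphenylsilane | CC(C)(C)[Si](OC/C=C(\C)CCBr)(c1ccccc1)c1ccccc1 | intermediate
28 | Grignard reagent derived from 27 | CC(C)(C)[Si](OC/C=C(\C)CC[Mg]Br)(c1ccccc1)c1ccccc1 | intermediate
29 | (4S,5S,8R,9S)-bromomagnesium C1–C10 enolate of the conjugate adduct | CC(C)(C)[Si](OC/C=C(\C)CC[C@]1(C)C2=C(O[Mg]Br)CC[C@](C)(C(=O)OCC[Si](C)(C)C)[C@H]2CC[C@H]1C)(c1ccccc1)c1ccccc1 | intermediate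
30 | (4S,5S,8R,9S)-C1 enol triflate (C1=C10) with the TBDPS-protected side chain on C9 and the TMSE ester on C4 | CC(C)(C)[Si](OC/C=C(\C)CC[C@]1(C)C2=C(OS(=O)(=O)C(F)(F)F)CC[C@](C)(C(=O)OCC[Si](C)(C)C)[C@H]2CC[C@H]1C)(c1ccccc1)c1ccccc1 | intermediate
31 | (4S,5S,8R,9S,13E)-15-(tert-butyldiphenylsilyloxy)halima-1(10),13-dien-18-oic acid 2-(trimethylsilyl)ethyl ester | CC(C)(C)[Si](OC/C=C(\C)CC[C@]1(C)C2=CCC[C@](C)(C(=O)OCC[Si](C)(C)C)[C@H]2CC[C@H]1C)(c1ccccc1)c1ccccc1 | intermediate
32 | (4S,5S,8R,9S,13E)-15-hydroxyhalima-1(10),13-dien-18-oic acid | OC/C=C(\C)CC[C@]1(C)C2=CCC[C@](C)(C(=O)O)[C@H]2CC[C@H]1C | intermediate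
33 | propanoic anhydride | CCC(=O)OC(=O)CC | starting material
34 | CNP0223570.1, (1S,5S,6R,8aS)-1,5,6-trimethyl-5-[(3E)-3-methyl-5-(propanoyloxy)pent-3-en-1-yl]-1,2,3,5,6,7,8,8a-octahydronaphthalene-1-carboxylic acid | CCC(=O)OC/C=C(\C)CC[C@]1(C)C2=CCC[C@](C)(C(=O)O)[C@H]2CC[C@H]1C | target

Total step count: 21. Longest linear sequence: 17 steps (steps 1–13 and 18–21); the side-chain branch (steps 14–17) joins at step 18.

Steps most likely to fail

1. Step 10. What may go wrong: facial control is eroded because the equatorial preference of the C8 methyl in the endo chair opposes the catalyst-preferred enal face, or the acid-labile silyl dienol ether is lost before it cyclises. The fallback replaces catalyst override by substrate control; it sets out from methyl methacrylate 2 and comes back at enone aldehyde 17. (S)-Citronellal F1 replaces 1, and steps 1–9 with unchanged reagents give the 6S series: enoate aldehyde F2, α-methylene aldehyde F3, allylic alcohol F4, allylic bromide F5, its allylzinc bromide F6, dienol F7, vinyl ketone F8, silyloxytriene ester F9, trienol F10 and trienal F11. In this series the equatorial C8 methyl and the endo-formyl, trans-fused chair lead to the C4/C5 configuration of the target, so Me2AlCl in CH2Cl2 at −78 °C (or the now matched catalyst of step 10) should give the 8S cycloadduct F12 by substrate control alone. Bu4NF then DBU as in step 11 would lead through the 8S keto aldehyde F13 to the 8-epi enone aldehyde F14. Longer base treatment (DBU, toluene, 60 °C) would equilibrate C8 through the extended C1–C10–C9–C8 dienolate towards 17, whose pseudoaxial C8 methyl avoids A(1,2) strain with the C9 methyl; the position of this equilibrium is uncertain, so the epimers are separated and F14 is recycled.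

2. Step 18. What may go wrong: conjugate addition to the tetrasubstituted enone is sluggish, so 1,2-addition or enolisation competes, and the functionalised homoallylic Grignard reagent may decompose by intramolecular SN2′ displacement of the allylic silyloxy group. The fallback adds a small unfunctionalised nucleophile and builds the trisubstituted alkene afterwards; it sets out from 20 and comes back at hydroxy acid 32. Commercial (4-bromobut-1-yn-1-yl)trimethylsilane F15 gives the Grignard reagent F16, which is added to 20 under the copper-catalysed conditions of step 18. The magnesium enolate F17 is triflated to enol triflate F18 and reduced as in step 19 to the silylalkyne F19. K2CO3 in MeOH removes the alkynyl silyl group to give terminal alkyne F20. Zirconium-catalysed methylalumination (AlMe3, Cp2ZrCl2), then n-BuLi and paraformaldehyde as in step 14, converts it through the alkenylalane F21 and its lithium aluminate F22 into the (13E)-allylic alcohol F23. Bu4NF then cleaves the TMSE ester to give 32.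

3. Step 1. What may go wrong: cross-metathesis between a trisubstituted alkene and a 1,1-disubstituted acrylate stalls at low conversion, or the methacrylate polymerises at the temperature needed. The fallback uses oxidative cleavage and olefination instead of metathesis; it sets out from 1 and comes back at 3. The aldehyde is masked as the dimethyl acetal F24 (HC(OMe)3, cat. TsOH, MeOH). Ozonolysis (O3, CH2Cl2/MeOH, −78 °C; Me2S) cleaves the trisubstituted alkene to the acetal aldehyde F25. Wittig olefination with commercial methyl 2-(triphenylphosphoranylidene)propanoate F26 (CH2Cl2, rt) gives the (E)-enoate acetal F27, and aqueous oxalic acid in THF releases 3.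

Further compounds
F1 | step 10 | (S)-citronellal | CC(C)=CCC[C@H](C)CC=O
F2 | step 10 | methyl (2E,6S)-2,6-dimethyl-8-oxooct-2-enoate | COC(=O)/C(C)=C/CC[C@H](C)CC=O
F3 | step 10 | methyl (2E,6S)-7-formyl-2,6-dimethylocta-2,7-dienoate | COC(=O)/C(C)=C/CC[C@H](C)C(=C)C=O
F4 | step 10 | methyl (2E,6S)-7-(hydroxymethyl)-2,6-dimethylocta-2,7-dienoate | COC(=O)/C(C)=C/CC[C@H](C)C(=C)CO
F5 | step 10 | methyl (2E,6S)-7-(bromomethyl)-2,6-dimethylocta-2,7-dienoate | COC(=O)/C(C)=C/CC[C@H](C)C(=C)CBr
F6 | step 10 | allylzinc bromide derived from F5 | COC(=O)/C(C)=C/CC[C@H](C)C(=C)C[Zn]Br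
F7 | step 10 | methyl (2E,6S)-9-hydroxy-2,6-dimethyl-7-methylideneundeca-2,10-dienoate | COC(=O)/C(C)=C/CC[C@H](C)C(=C)CC(O)C=C
F8 | step 10 | methyl (2E,6S)-2,6-dimethyl-7-methylidene-9-oxoundeca-2,10-dienoate | COC(=O)/C(C)=C/CC[C@H](C)C(=C)CC(=O)C=C
F9 | step 10 | methyl (2E,6S,8Z)-9-(tert-butyldimethylsilyloxy)-2,6-dimethyl-7-methylideneundeca-2,8,10-trienoate | COC(=O)/C(C)=C/CC[C@H](C)C(=C)/C=C(\O[Si](C)(C)C(C)(C)C)C=C
F10 | step 10 | (2E,6S,8Z)-9-(tert-butyldimethylsilyloxy)-2,6-dimethyl-7-methylideneundeca-2,8,10-trien-1-ol | OC/C(C)=C/CC[C@H](C)C(=C)/C=C(\O[Si](C)(C)C(C)(C)C)C=C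
F11 | step 10 | (2E,6S,8Z)-9-(tert-butyldimethylsilyloxy)-2,6-dimethyl-7-methylideneundeca-2,8,10-trienal | O=C/C(C)=C/CC[C@H](C)C(=C)/C=C(\O[Si](C)(C)C(C)(C)C)C=C
F12 | step 10 | (4S,5S,8S,10R)-cycloadduct (8-epimer of 15) | C=C1[C@@H]2C(O[Si](C)(C)C(C)(C)C)=CC[C@](C)(C=O)[C@H]2CC[C@@H]1C
F13 | step 10 | (4S,5S,8S,10R)-β,γ-unsaturated keto aldehyde (8-epimer of 16) | C=C1[C@@H]2C(=O)CC[C@](C)(C=O)[C@H]2CC[C@@H]1C
F14 | step 10 | (4S,5R,8S)-enone aldehyde (8-epimer of 17) | CC1=C2C(=O)CC[C@](C)(C=O)[C@H]2CC[C@@H]1C
F15 | step 18 | (4-bromobut-1-yn-1-yl)trimethylsilane | C[Si](C)(C)C#CCCBr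
F16 | step 18 | Grignard reagent derived from F15 | C[Si](C)(C)C#CCC[Mg]Br
F17 | step 18 | (4S,5S,8R,9S)-bromomagnesium enolate of the butynyl adduct | C[Si](C)(C)C#CCC[C@]1(C)C2=C(O[Mg]Br)CC[C@](C)(C(=O)OCC[Si](C)(C)C)[C@H]2CC[C@H]1C
F18 | step 18 | (4S,5S,8R,9S)-C1 enol triflate with 4-(trimethylsilyl)but-3-ynyl on C9 | C[Si](C)(C)C#CCC[C@]1(C)C2=C(OS(=O)(=O)C(F)(F)F)CC[C@](C)(C(=O)OCC[Si](C)(C)C)[C@H]2CC[C@H]1C
F19 | step 18 | (4S,5S,8R,9S)-Δ1(10)-ene TMSE ester with 4-(trimethylsilyl)but-3-ynyl on C9 | C[Si](C)(C)C#CCC[C@]1(C)C2=CCC[C@](C)(C(=O)OCC[Si](C)(C)C)[C@H]2CC[C@H]1C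
F20 | step 18 | (4S,5S,8R,9S)-Δ1(10)-ene TMSE ester with but-3-ynyl on C9 | C#CCC[C@]1(C)C2=CCC[C@](C)(C(=O)OCC[Si](C)(C)C)[C@H]2CC[C@H]1C
F21 | step 18 | (E)-alkenyldimethylalane from methylalumination of F20 | C[Al](C)/C=C(\C)CC[C@]1(C)C2=CCC[C@](C)(C(=O)OCC[Si](C)(C)C)[C@H]2CC[C@H]1C
F22 | step 18 | lithium butyl(dimethyl)alkenylaluminate from F21 | [Li+].CCCC[Al-](C)(C)/C=C(\C)CC[C@]1(C)C2=CCC[C@](C)(C(=O)OCC[Si](C)(C)C)[C@H]2CC[C@H]1C
F23 | step 18 | (4S,5S,8R,9S,13E)-15-hydroxyhalima-1(10),13-dien-18-oic acid 2-(trimethylsilyl)ethyl ester | OC/C=C(\C)CC[C@]1(C)C2=CCC[C@](C)(C(=O)OCC[Si](C)(C)C)[C@H]2CC[C@H]1C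
F24 | step 1 | (R)-citronellal dimethyl acetal, (6R)-8,8-dimethoxy-2,6-dimethyloct-2-ene | CC(C)=CCC[C@@H](C)CC(OC)OC
F25 | step 1 | (4R)-6,6-dimethoxy-4-methylhexanal | O=CCC[C@@H](C)CC(OC)OC
F26 | step 1 | methyl 2-(triphenylphosphoranylidene)propanoate | COC(=O)C(C)=P(c1ccccc1)(c1ccccc1)c1ccccc1
F27 | step 1 | methyl (2E,6R)-8,8-dimethoxy-2,6-dimethyloct-2-enoate | COC(=O)/C(C)=C/CC[C@@H](C)CC(OC)OC
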